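**Retrosynthetic overview**

1. The side-chain ester C–O bond is cut last (shikonin plus 3-hydroxy-3-methylbutanoic acid). The naphthazarin is traced back through a 5,8-dimethoxy-1,4-naphthoquinone to a 5,8-dimethoxy-1,4-epoxy-1,4-dihydronaphthalene.
2. Feature used: the ring-fusion carbons C4a and C8a are adjacent carbons of the benzene ring C4a–C5–C6–C7–C8–C8a, which bears the same oxygen substituent at C5 and at C8. They hold the carbonyl carbons C4 and C1, and the chain C1–C2–C3–C4 with the side chain on C2 is the carbon skeleton of a 3-substituted furan.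
3. Key disconnection: C4–C4a and C1–C8a, giving symmetric 3,6-dimethoxybenzyne and an (R)-3-furyl carbinol silyl ether, joined by a [4+2] cycloaddition.
4. Ring order: the oxygenated benzene ring is bought (2,5-dimethoxyphenol) and the furan is bought (3-bromofuran). The second six-membered ring is closed in the key step, then aromatised and oxidised. The only stereocentre (side-chain C1') is set before the key step by CBS reduction of a 3-furyl ketone.

Key step: step 8

Remark: naphthalene numbering of the target is used (side chain on C2, carbinol carbon C1'). The carbinol centre of the target is (R), and the two naphthazarin tautomers are one compound.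

**Route**

Step 1
Reactants: 1 2,5-dimethoxyphenol
Product: 2 2,5-dimethoxyphenyl N-isopropylcarbamate
Conditions: i-PrNCO (1.2 equiv), Et3N (0.2 equiv), CH2Cl2, rt
Reagents that add atoms: isopropyl isocyanate, CC(C)N=C=O
Why: Base-catalysed addition of the phenol O–H across the isocyanate (carbamoylation) installs, without any by-product, the secondary carbamate that directs metalation and can later be removed under mild base.

Step 2
Reactants: 2 2,5-dimethoxyphenyl N-isopropylcarbamate
Product: 6 3,6-dimethoxy-2-(trimethylsilyl)phenyl N-isopropylcarbamate, via N-silyl carbamate 3 (not isolated), via aryllithium 4 (not isolated), via C,N-bis-silyl carbamate 5 (not isolated)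
Conditions: TMSOTf (1.1 equiv), TMEDA (1.1 equiv), Et2O, 0 °C to rt; then TMEDA (2 equiv), n-BuLi (2 equiv), −78 °C; then TMSCl (3 equiv), −78 °C to rt; aq. NaHSO4 work-up
Reagents that add atoms: chlorotrimethylsilane, C[Si](C)(C)Cl (the N-silyl group of 3 to 5 comes from trimethylsilyl triflate, C[Si](C)(C)OS(=O)(=O)C(F)(F)F, and is lost on work-up)
Why: Directed ortho-metalation, in which in-flask N-silylation masks the N–H, the carbamate and the C5 methoxy group together direct n-BuLi/TMEDA to the only free ortho position (C6, between them), TMSCl traps the aryllithium, and the N–Si bond is hydrolysed on work-up.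

Step 3
Reactants: 6 3,6-dimethoxy-2-(trimethylsilyl)phenyl N-isopropylcarbamate
Product: 8 3,6-dimethoxy-2-(trimethylsilyl)phenyl trifluoromethanesulfonate, via silyl phenol 7 (not isolated)
Conditions: DBU (1.5 equiv), Et2NH (1.2 equiv), MeCN, 40 °C; then PhNTf2 (1.5 equiv), rt
Reagents that add atoms: N-phenylbis(trifluoromethanesulfonimide), O=S(=O)(N(c1ccccc1)S(=O)(=O)C(F)(F)F)C(F)(F)F
Why: DBU induces E1cB loss of isopropyl isocyanate from the secondary carbamate (trapped by Et2NH as a urea), and the hindered phenoxide is O-triflated in the same flask by PhNTf2 without touching the aryl–silicon bond.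

Step 4
Reactants: 9 4-methylpent-3-enoic acid
Product: 11 N-methoxy-N,4-dimethylpent-3-enamide, via acyl imidazole 10 (not isolated)
Conditions: 1,1'-carbonyldiimidazole (1.1 equiv), CH2Cl2, 0 °C to rt; then MeNH(OMe)·HCl (1.2 equiv), rt
Reagents that add atoms: N,O-dimethylhydroxylamine hydrochloride, CNOC.Cl
Why: Activation of the acid as its acyl imidazole followed by aminolysis (Weinreb amide formation) runs under near-neutral conditions that leave the β,γ-alkene in place.

Step 5
Reactants: 12 3-bromofuran; 11 N-methoxy-N,4-dimethylpent-3-enamide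
Product: 15 1-(furan-3-yl)-4-methylpent-3-en-1-one, via furan-3-yllithium 13 (not isolated), via lithium hemiaminal adduct 14 (not isolated)
Conditions: n-BuLi (1.3 equiv), THF, −78 °C; then 11 (1.0 equiv), −78 °C; 1 M HCl quench, 0 °C
Reagents that add atoms: none
Why: Bromine–lithium exchange at −78 °C gives furan-3-yllithium without migration to C2, and its addition to the amide stops at the chelated tetrahedral adduct (Weinreb ketone synthesis), so the ketone appears only on cold quench and over-addition and base-induced conjugation of the alkene are avoided.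

Step 6
Reactants: 15 1-(furan-3-yl)-4-methylpent-3-en-1-one
Product: 17 (R)-1-(furan-3-yl)-4-methylpent-3-en-1-ol, via boronate ester 16 (not isolated)
Conditions: (S)-2-methyl-CBS-oxazaborolidine (0.2 equiv), catecholborane (1.5 equiv), toluene, −78 °C; MeOH, then aq. NaOH work-up
Reagents that add atoms: none
Why: Corey–Bakshi–Shibata reduction, in which the (S)-oxazaborolidine treats the flat furyl ring as the large ketone substituent and delivers hydride to the face that gives the (R)-carbinol, as it does for aryl alkyl ketones, while catecholborane at −78 °C does not hydroborate the trisubstituted alkene.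

Step 7
Reactants: 17 (R)-1-(furan-3-yl)-4-methylpent-3-en-1-ol
Product: 18 (R)-tert-butyl{[1-(furan-3-yl)-4-methylpent-3-en-1-yl]oxy}dimethylsilane
Conditions: TBSCl (1.3 equiv), imidazole (2.5 equiv), DMF, rt
Reagents that add atoms: tert-butyldimethylsilyl chloride, CC(C)(C)[Si](C)(C)Cl
Why: Imidazole-promoted O-silylation (silyl ether formation) masks the only O–H that could add to the aryne and does not involve the bonds of the stereocentre.

Step 8
Reactants: 8 3,6-dimethoxy-2-(trimethylsilyl)phenyl trifluoromethanesulfonate; 18 (R)-tert-butyl{[1-(furan-3-yl)-4-methylpent-3-en-1-yl]oxy}dimethylsilane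
Product: 20 2-[(R)-1-(tert-butyldimethylsilyloxy)-4-methylpent-3-enyl]-5,8-dimethoxy-1,4-dihydro-1,4-epoxynaphthalene (both bridgehead diastereomers), via 3,6-dimethoxybenzyne 19 (not isolated)
Conditions: 8 (1.5 equiv), 18 (1.0 equiv), CsF (3 equiv), MeCN, rt
Reagents that add atoms: none
Why: Fluoride attacks the trimethylsilyl group of 8 and the resulting aryl anion expels triflate (1,2-elimination) to give aryne 19, which the furan diene of 18 captures across its C2 and C5 positions in a concerted, suprafacial [4+2] cycloaddition. The closest known reaction type is the aryne–furan Diels–Alder reaction, which is established for 3,6-dimethoxybenzyne and simple furans. One ring is closed, the six-membered carbocycle C1–C2–C3–C4–C4a–C8a that becomes the quinone ring, in an intermolecular cycloaddition mode that forms C1–C8a and C4–C4a together and keeps the furan oxygen as a 1,4-bridge. The two bridgehead centres are necessarily cis to each other, but nothing controls their sense relative to the (R) side-chain centre, so two diastereomers are expected, which is of no consequence because both centres become sp2 in step 9. No regiocontrol is needed because the identical methoxy groups on either side of the aryne bond make both orientations of addition give one constitution. The needed chemoselectivity for the furan over an ene reaction at the trisubstituted alkene rests on the much higher diene reactivity of furan, and neutral CsF in MeCN at room temperature should leave the secondary silyl ether and the carbinol centre untouched.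

Step 9
Reactants: 20 2-[(R)-1-(tert-butyldimethylsilyloxy)-4-methylpent-3-enyl]-5,8-dimethoxy-1,4-dihydro-1,4-epoxynaphthalene
Product: 23 2-[(R)-1-(tert-butyldimethylsilyloxy)-4-methylpent-3-enyl]-5,8-dimethoxynaphthalene-1,4-dione, via 2-substituted naphthol 21 (not isolated), via 3-substituted naphthol 22 (not isolated)
Conditions: CF3CO2H (0.2 equiv), CH2Cl2, 0 °C; Et3N, concentrate; then (KSO3)2NO (2.5 equiv), KH2PO4, H2O/acetone, rt
Reagents that add atoms: potassium nitrosodisulfonate (Fremy's salt), [K+].[K+].[O]N(S(=O)(=O)[O-])S(=O)(=O)[O-]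
Why: Acid-catalysed opening of the oxygen bridge to an allylic, benzylic cation and loss of the bridgehead proton (oxanorbornadiene-to-naphthol isomerisation) is very easy on this electron-rich ring and gives either regioisomeric naphthol, and Teuber oxidation at the free para position converts both into the same 1,4-quinone under buffered conditions that spare the silyl ether, the alkene and the carbinol centre.

Step 10
Reactants: 23 2-[(R)-1-(tert-butyldimethylsilyloxy)-4-methylpent-3-enyl]-5,8-dimethoxynaphthalene-1,4-dione
Product: 25 2-[(R)-1-(tert-butyldimethylsilyloxy)-4-methylpent-3-enyl]-5,8-dihydroxynaphthalene-1,4-dione, via diquinone 24 (not isolated)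
Conditions: AgO (5 equiv), 6 N HNO3, 1,4-dioxane, rt, 5–10 min; then aq. Na2S2O4, 0 °C, brief, air
Reagents that add atoms: water, O
Why: Oxidative demethylation by divalent silver, formed from AgO in HNO3, turns the deactivated para-dimethoxy ring into a second quinone with water supplying the new carbonyl oxygens, and two-electron reduction of the strongly oxidising diquinone by Na2S2O4 gives the naphthazarin, so no Lewis acid meets the acid-sensitive side chain.

Step 11
Reactants: 25 2-[(R)-1-(tert-butyldimethylsilyloxy)-4-methylpent-3-enyl]-5,8-dihydroxynaphthalene-1,4-dione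
Product: 26 shikonin (5,8-dihydroxy-2-[(R)-1-hydroxy-4-methylpent-3-enyl]naphthalene-1,4-dione)
Conditions: HF·pyridine, pyridine, THF, 0 °C to rt
Reagents that add atoms: none
Why: Fluoride-mediated Si–O cleavage (desilylation) in a pyridine-buffered, mildly acidic medium frees the carbinol without exposing the base-sensitive naphthazarin to alkoxide and without breaking the C–O bond of the stereocentre.

Step 12
Reactants: 26 shikonin; 27 3-hydroxy-3-methylbutanoic acid
Product: 28 beta-HIVS, (R)-1-(5,8-dihydroxy-1,4-dioxo-1,4-dihydronaphthalen-2-yl)-4-methylpent-3-enyl 3-hydroxy-3-methylbutanoate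
Conditions: 27 (1.5 equiv), DCC (1.5 equiv), DMAP (0.1 equiv), CH2Cl2, 0 °C to rt
Reagents that add atoms: none
Why: Steglich esterification acylates only the secondary side-chain hydroxyl, because the two peri hydroxyls are held in hydrogen bonds to the quinone carbonyls and the tertiary hydroxyl of the acid is too hindered to compete, and acylation at oxygen leaves the (R) centre unchanged.

**Compound list**

1 | 2,5-dimethoxyphenol | COc1ccc(OC)c(O)c1 | starting material
2 | 2,5-dimethoxyphenyl N-isopropylcarbamate | COc1ccc(OC)c(OC(=O)NC(C)C)c1 | intermediate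
3 | 2,5-dimethoxyphenyl N-isopropyl-N-(trimethylsilyl)carbamate | COc1ccc(OC)c(OC(=O)N(C(C)C)[Si](C)(C)C)c1 | intermediate (not isolated)
4 | 6-lithio derivative of 3 (lithium between the carbamate oxygen and the C5 methoxy group) | COc1ccc(OC)c(OC(=O)N(C(C)C)[Si](C)(C)C)c1[Li] | intermediate (not isolated)
5 | 3,6-dimethoxy-2-(trimethylsilyl)phenyl N-isopropyl-N-(trimethylsilyl)carbamate | COc1ccc(OC)c(OC(=O)N(C(C)C)[Si](C)(C)C)c1[Si](C)(C)C | intermediate (not isolated)
6 | 3,6-dimethoxy-2-(trimethylsilyl)phenyl N-isopropylcarbamate | COc1ccc(OC)c(OC(=O)NC(C)C)c1[Si](C)(C)C | intermediate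
7 | 3,6-dimethoxy-2-(trimethylsilyl)phenol (present as its DBU salt) | COc1ccc(OC)c(O)c1[Si](C)(C)C | intermediate (not isolated)
8 | 3,6-dimethoxy-2-(trimethylsilyl)phenyl trifluoromethanesulfonate | COc1ccc(OC)c([Si](C)(C)C)c1OS(=O)(=O)C(F)(F)F | intermediate
9 | 4-methylpent-3-enoic acid | CC(C)=CCC(=O)O | starting material
10 | 1-(imidazol-1-yl)-4-methylpent-3-en-1-one | CC(C)=CCC(=O)n1ccnc1 | intermediate (not isolated)
11 | N-methoxy-N,4-dimethylpent-3-enamide | CC(C)=CCC(=O)N(C)OC | intermediate
12 | 3-bromofuran | Brc1ccoc1 | starting material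
13 | furan-3-yllithium | [Li]c1ccoc1 | intermediate (not isolated)
14 | lithium 1-(furan-3-yl)-1-[methoxy(methyl)amino]-4-methylpent-3-en-1-olate | CC(C)=CCC(O[Li])(N(C)OC)c1ccoc1 | intermediate (not isolated)
15 | 1-(furan-3-yl)-4-methylpent-3-en-1-one | CC(C)=CCC(=O)c1ccoc1 | intermediate
16 | 2-{[(R)-1-(furan-3-yl)-4-methylpent-3-en-1-yl]oxy}-1,3,2-benzodioxaborole | CC(C)=CC[C@@H](OB1Oc2ccccc2O1)c1ccoc1 | intermediate (not isolated)
17 | (R)-1-(furan-3-yl)-4-methylpent-3-en-1-ol | CC(C)=CC[C@@H](O)c1ccoc1 | intermediate
18 | (R)-tert-butyl{[1-(furan-3-yl)-4-methylpent-3-en-1-yl]oxy}dimethylsilane | CC(C)=CC[C@@H](O[Si](C)(C)C(C)(C)C)c1ccoc1 | intermediate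
19 | 3,6-dimethoxybenzyne | COC1=CC=C(OC)C#C1 | intermediate (not isolated)
20 | 2-[(R)-1-(tert-butyldimethylsilyloxy)-4-methylpent-3-enyl]-5,8-dimethoxy-1,4-dihydro-1,4-epoxynaphthalene, both bridgehead diastereomers | CC(C)=CC[C@@H](O[Si](C)(C)C(C)(C)C)C1=CC2OC1c1c(OC)ccc(OC)c12 | intermediate
21 | 2-[(R)-1-(tert-butyldimethylsilyloxy)-4-methylpent-3-enyl]-5,8-dimethoxynaphthalen-1-ol | CC(C)=CC[C@@H](O[Si](C)(C)C(C)(C)C)c1ccc2c(OC)ccc(OC)c2c1O | intermediate (not isolated)
22 | 3-[(R)-1-(tert-butyldimethylsilyloxy)-4-methylpent-3-enyl]-5,8-dimethoxynaphthalen-1-ol | CC(C)=CC[C@@H](O[Si](C)(C)C(C)(C)C)c1cc(O)c2c(OC)ccc(OC)c2c1 | intermediate (not isolated)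
23 | 2-[(R)-1-(tert-butyldimethylsilyloxy)-4-methylpent-3-enyl]-5,8-dimethoxynaphthalene-1,4-dione | CC(C)=CC[C@@H](O[Si](C)(C)C(C)(C)C)C1=CC(=O)c2c(OC)ccc(OC)c2C1=O | intermediate
24 | 2-[(R)-1-(tert-butyldimethylsilyloxy)-4-methylpent-3-enyl]naphthalene-1,4,5,8-tetrone | CC(C)=CC[C@@H](O[Si](C)(C)C(C)(C)C)C1=CC(=O)C2=C(C1=O)C(=O)C=CC2=O | intermediate (not isolated)
25 | 2-[(R)-1-(tert-butyldimethylsilyloxy)-4-methylpent-3-enyl]-5,8-dihydroxynaphthalene-1,4-dione | CC(C)=CC[C@@H](O[Si](C)(C)C(C)(C)C)C1=CC(=O)c2c(O)ccc(O)c2C1=O | intermediate
26 | shikonin, 5,8-dihydroxy-2-[(R)-1-hydroxy-4-methylpent-3-enyl]naphthalene-1,4-dione | CC(C)=CC[C@@H](O)C1=CC(=O)c2c(O)ccc(O)c2C1=O | intermediate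
27 | 3-hydroxy-3-methylbutanoic acid | CC(C)(O)CC(=O)O | starting material
28 | beta-HIVS, (R)-1-(5,8-dihydroxy-1,4-dioxo-1,4-dihydronaphthalen-2-yl)-4-methylpent-3-enyl 3-hydroxy-3-methylbutanoate | CC(C)=CC[C@@H](OC(=O)CC(C)(C)O)C1=CC(=O)c2c(O)ccc(O)c2C1=O | target

**Step count and risks**

Total step count: 12. Longest linear sequence: 9 steps (steps 4 to 12, from 4-methylpent-3-enoic acid). The aryne precursor arm is 3 steps (steps 1 to 3).

Steps most likely to fail:

1. Step 10. The strongly acidic and oxidising medium may strip the silyl ether and let the side chain cyclise, may oxidise the trisubstituted alkene, or may let the diquinone decompose before it is reduced. Over-reduction may also expel the benzylic oxygen. The fallback sets out from 23 and comes back at 25, moving the quinone to the other ring, which the naphthazarin tautomerism allows. Reductive acetylation of 23 (Zn dust, Ac2O, Et3N, rt) should give 2-[(R)-1-(tert-butyldimethylsilyloxy)-4-methylpent-3-enyl]-5,8-dimethoxynaphthalene-1,4-diyl diacetate F1. Oxidative demethylation with (NH4)2Ce(NO3)6 in MeCN/H2O at 0 °C should then attack the dimethoxy ring, which is now the more electron-rich one, and give 5,8-diacetoxy-6-[(R)-1-(tert-butyldimethylsilyloxy)-4-methylpent-3-enyl]naphthalene-1,4-dione F2. Mild methanolysis of the two aryl acetates (K2CO3, MeOH, 0 °C, then dilute acid) returns to 25.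

2. Step 9. Under acid the silyloxy group ortho to the new naphthol hydroxyl may ionise (ortho-quinone methide formation), with loss or racemisation of the carbinol centre. The ring-opening cation may be captured by the side-chain alkene, and the nitroxide may attack the ortho position of the 3-substituted naphthol to give an ortho-quinone. The fallback sets out from 20 and comes back at 23 by a neutral, metal-mediated path. Isomerisation with catalytic [Rh(CO)2Cl]2 in toluene (C–O insertion at the bridgehead, then β-hydride elimination and tautomerisation) should give the same naphthols 21 and 22 without any cation. Para-selective aerobic oxidation with catalytic Co(salen) under O2 in MeCN should then give 23. This fallback makes no compound outside the list (F0).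

3. Step 6. Facial discrimination between the small furyl ring and the CH2 chain may be insufficient, eroding enantiomeric purity, and the alkene may migrate into conjugation with the ketone (a hazard already in step 5). The fallback sets out from 12 and comes back at 18, avoiding the ketone altogether. Furan-3-yllithium 13 is formylated with DMF to furan-3-carbaldehyde F3, which can also be bought. Brown allylation with (+)-B-allyldiisopinocampheylborane (from (+)-Ipc2BOMe and allylMgBr, Et2O, −78 °C, oxidative work-up) should give (R)-1-(furan-3-yl)but-3-en-1-ol F4. This is the reagent antipode, derived from (−)-α-pinene, that converts benzaldehyde into the (R)-homoallylic alcohol. Silylation (TBSCl, imidazole, DMF) gives its silyl ether (R)-tert-butyl{[1-(furan-3-yl)but-3-en-1-yl]oxy}dimethylsilane F5. Cross-metathesis with excess 2-methylbut-2-ene (second-generation Grubbs catalyst, CH2Cl2, 40 °C) installs the trisubstituted alkene and returns to 18.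

**Further compounds**

F1 | step 10 | 2-[(R)-1-(tert-butyldimethylsilyloxy)-4-methylpent-3-enyl]-5,8-dimethoxynaphthalene-1,4-diyl diacetate | CC(C)=CC[C@@H](O[Si](C)(C)C(C)(C)C)c1cc(OC(C)=O)c2c(OC)ccc(OC)c2c1OC(C)=O
F2 | step 10 | 5,8-diacetoxy-6-[(R)-1-(tert-butyldimethylsilyloxy)-4-methylpent-3-enyl]naphthalene-1,4-dione | CC(C)=CC[C@@H](O[Si](C)(C)C(C)(C)C)c1cc(OC(C)=O)c2C(=O)C=CC(=O)c2c1OC(C)=O
F0 | step 9 | none | none
F3 | step 6 | furan-3-carbaldehyde | O=Cc1ccoc1
F4 | step 6 | (R)-1-(furan-3-yl)but-3-en-1-ol | C=CC[C@@H](O)c1ccoc1
F5 | step 6 | (R)-tert-butyl{[1-(furan-3-yl)but-3-en-1-yl]oxy}dimethylsilane | C=CC[C@@H](O[Si](C)(C)C(C)(C)C)c1ccoc1
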